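The 17-membered ring of the target (N1 lactam NH, C2 carbonyl, C3, C4 bearing nonyl, N5, N9, N14) holds a β-amino acid segment N5–C4–C3–C2. In it, C2 is a lone carbon between C3 and nitrogen. This carbon comes from CO. Cobalt-catalysed carbonylation of the three-membered ring N5–C3–C4 cuts N5–C3 and forms C2–C3 and C2–N5 in one operation, giving a four-membered lactam with C4 untouched. The precursor is an (R)-2-nonylaziridine whose nitrogen carries the complete spermine chain, with N9, N14 and N1 masked as Boc carbamates. Acidic methanolysis then frees a tetraamino ester, and an antimony template closes the N1–C2 amide.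

Key step: step 6

Remark on the chemistry: with the priorities N5 > C3 > nonyl > H, C4 is R in the target, the tetraamino ester, the β-lactam and the aziridine, which all share one spatial arrangement. The single inversion of the route must therefore start from an S carbinol, and hence from the S epoxide.

Step 1
Reactants: 1 1-undecene
Product: 2 rac-2-nonyloxirane (1,2-epoxyundecane)
Conditions: mCPBA (1.2 equiv), CH2Cl2, 0 °C → rt
Reagents that add atoms: mCPBA (3-chloroperoxybenzoic acid), O=C(OO)c1cccc(Cl)c1
Why: Prilezhaev epoxidation of an unhindered terminal alkene; the new stereocentre is formed as a racemate and is sorted out in step 2.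

Step 2
Reactants: 2 rac-2-nonyloxirane
Product: 3 (S)-2-nonyloxirane
Conditions: (S,S)-(salen)Co(OAc) (0.5 mol %; salen = N,N'-bis(3,5-di-tert-butylsalicylidene)cyclohexane-1,2-diamine dianion), H2O (0.55 equiv), neat with a little THF, 0 °C → rt; vacuum distillation
Reagents that add atoms: none
Why: Jacobsen hydrolytic kinetic resolution, in which the S,S catalyst hydrates the R epoxide much faster at its terminal carbon, so that the S enantiomer, the source of the C4 configuration, remains and is distilled away from the diol.

Step 3
Reactants: 4 spermine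
Product: 7 N1,N4,N9-tri-Boc-spermine (one primary amine free), via mono-trifluoroacetamide 5 (not isolated), via tri-Boc trifluoroacetamide 6 (not isolated)
Conditions: CF3CO2Et (1.0 equiv), MeOH, −78 → 0 °C; Boc2O (4 equiv), 0 °C → rt; conc. aq NH3, rt (one pot)
Reagents that add atoms: di-tert-butyl dicarbonate, CC(C)(C)OC(=O)OC(=O)OC(C)(C)C; ethyl trifluoroacetate, CCOC(=O)C(F)(F)F (its CF3CO group is present in 5 and 6 only)
Why: Statistical mono-trifluoroacetylation of one primary amine, Boc protection of the three remaining nitrogens and selective ammonolysis of the labile trifluoroacetamide form the standard one-pot desymmetrisation of spermine; no stereocentre is involved.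

Step 4
Reactants: 3 (S)-2-nonyloxirane; 7 N1,N4,N9-tri-Boc-spermine
Product: 8 (S)-1-amino-undecan-2-ol whose nitrogen carries the chain (CH2)3N(Boc)(CH2)4N(Boc)(CH2)3NHBoc
Conditions: 7 (1.5 equiv, excess recovered), i-PrOH, 80 °C, sealed tube
Reagents that add atoms: none
Why: SN2 aminolysis of a terminal epoxide in a protic solvent takes place at the unsubstituted carbon, so the C–O bond at the stereocentre is untouched (S retained), the carbamates are inert, and the excess of amine suppresses a second alkylation.

Step 5
Reactants: 8 (S)-amino alcohol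
Product: 9 (R)-2-nonylaziridine whose nitrogen carries the chain (CH2)3N(Boc)(CH2)4N(Boc)(CH2)3NHBoc
Conditions: PPh3 (1.3 equiv), DIAD (1.3 equiv), THF, 0 °C → rt; chromatography on basic alumina
Reagents that add atoms: none
Why: Mitsunobu-type cyclodehydration of a 1,2-amino alcohol, in which only the oxygen is activated as an oxyphosphonium group and the neighbouring secondary amine displaces Ph3P=O in a 3-exo-tet SN2 step, so the carbinol carbon is inverted from S to R, while the carbamate N–H is too weakly acidic to take part.

Step 6
Reactants: 9 (R)-aziridine; 10 carbon monoxide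
Product: 11 (R)-4-nonylazetidin-2-one whose nitrogen carries the chain (CH2)3N(Boc)(CH2)4N(Boc)(CH2)3NHBoc
Conditions: Co2(CO)8 (10 mol %), CO (35 bar), DME, 100 °C, steel autoclave
Reagents that add atoms: carbon monoxide (10), [C-]#[O+]
Why: In the donor solvent the dimer disproportionates into a cationic divalent cobalt Lewis acid and Co(CO)4−; the cation binds the basic ring nitrogen, the cobaltate opens the ring by backside attack at the unsubstituted carbon C3, CO migrates into the new Co–C3 bond (C2–C3), and the liberated metal amide N5 attacks the acylcobalt carbon (C2–N5), which returns the cobaltate. The closest known reaction type is the cobalt-carbonyl-catalysed carbonylative ring expansion of N-alkyl-2-alkylaziridines to 4-alkylazetidin-2-ones, applied here to a new molecule. The azetidinone ring closes in the 4-exo-trig mode. No stereocentre is created, and because the C4–N5 bond and the other three bonds of C4 stay intact, the R configuration of 9 passes unchanged into 11. The step needs regioselectivity for N5–C3 over N5–C4 cleavage, which the nonyl branch secures by shielding C4 from the bulky nucleophile. It also needs chemoselectivity, which is secured because N9, N14 and N1 are non-basic carbamates that are stable at this temperature and leave the aziridine nitrogen as the only good donor for the Lewis acid.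

Step 7
Reactants: 11 (R)-β-lactam
Product: 13 methyl (R)-3-{[3-({4-[(3-aminopropyl)amino]butyl}amino)propyl]amino}dodecanoate, via deprotected β-lactam 12 (not isolated)
Conditions: HCl (3 M in MeOH), 0 °C → reflux; evaporate; NaOMe (4.0 equiv), MeOH, 0 °C, filter
Reagents that add atoms: methanol, CO
Why: Acidolysis of the tert-butyl carbamates followed by acid-catalysed methanolysis of the strained azetidinone (acyl–N cleavage) is standard β-lactam to β-amino ester chemistry; all amines stay protonated until the lactam is open, which blocks acyl migration, and C4 is not a reacting centre.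

Step 8
Reactants: 13 (R)-tetraamino ester
Product: 14 (R)-4-nonyl-1,5,9,14-tetraazacycloheptadecan-2-one (target)
Conditions: Sb(OEt)3 (1.2 equiv), toluene (5 mM), reflux through 4 Å MS (Soxhlet); aqueous work-up
Reagents that add atoms: none
Why: Antimony-templated macrolactamisation of tetraamino esters, a reaction type developed for 17-membered spermine lactams, in which Sb–N bonds formed with loss of ethanol gather the chain around one metal centre and deliver the terminal primary nitrogen N1 to the ester carbon C2 under neutral conditions that leave C4 untouched.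

Compound list
1 | 1-undecene | C=CCCCCCCCCC | starting material
2 | rac-2-nonyloxirane | CCCCCCCCCC1CO1 | intermediate
3 | (S)-2-nonyloxirane | CCCCCCCCC[C@H]1CO1 | intermediate
4 | spermine | NCCCNCCCCNCCCN | starting material
5 | N-[3-({4-[(3-aminopropyl)amino]butyl}amino)propyl]-2,2,2-trifluoroacetamide | NCCCNCCCCNCCCNC(=O)C(F)(F)F | intermediate
6 | N1,N4,N9-tri-Boc-N12-trifluoroacetylspermine | FC(F)(F)C(=O)NCCCN(C(=O)OC(C)(C)C)CCCCN(C(=O)OC(C)(C)C)CCCNC(=O)OC(C)(C)C | intermediate
7 | N1,N4,N9-tri-Boc-spermine | NCCCN(C(=O)OC(C)(C)C)CCCCN(C(=O)OC(C)(C)C)CCCNC(=O)OC(C)(C)C | intermediate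
8 | (S)-1-(tri-Boc-spermin-N12-yl)undecan-2-ol | CCCCCCCCC[C@H](O)CNCCCN(C(=O)OC(C)(C)C)CCCCN(C(=O)OC(C)(C)C)CCCNC(=O)OC(C)(C)C | intermediate
9 | (R)-2-nonyl-1-(tri-Boc-spermine chain)aziridine | CCCCCCCCC[C@@H]1CN1CCCN(C(=O)OC(C)(C)C)CCCCN(C(=O)OC(C)(C)C)CCCNC(=O)OC(C)(C)C | intermediate
10 | carbon monoxide | [C-]#[O+] | starting material
11 | (R)-4-nonyl-1-(tri-Boc-spermine chain)azetidin-2-one | CCCCCCCCC[C@@H]1CC(=O)N1CCCN(C(=O)OC(C)(C)C)CCCCN(C(=O)OC(C)(C)C)CCCNC(=O)OC(C)(C)C | intermediate
12 | (R)-1-[3-({4-[(3-aminopropyl)amino]butyl}amino)propyl]-4-nonylazetidin-2-one (trihydrochloride in the flask) | CCCCCCCCC[C@@H]1CC(=O)N1CCCNCCCCNCCCN | intermediate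
13 | methyl (R)-3-{[3-({4-[(3-aminopropyl)amino]butyl}amino)propyl]amino}dodecanoate | CCCCCCCCC[C@@H](NCCCNCCCCNCCCN)CC(=O)OC | intermediate
14 | (R)-4-nonyl-1,5,9,14-tetraazacycloheptadecan-2-one | CCCCCCCCC[C@@H]1CC(=O)NCCCNCCCCNCCCN1 | target

Total step count: 8. Longest linear sequence: 7 steps (steps 1, 2, 4, 5, 6, 7, 8); step 3 is the convergent branch.

Steps most likely to fail

**Step 6 (CO insertion).**
- What may go wrong: the three carbamate carbonyls may tie up the Lewis-acidic cobalt cation, so that ring opening stalls. The ring-opened nitrogen may be captured by the neighbouring N9 carbamate. The aziridine may also oligomerise at the temperature needed.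
- Fallback from 3 and 7 back to 13. It uses no carbonylation: N5–C4 is made by stereospecific substitution and C2 comes from an alkene carbon. Amine 7 is sulfonylated with 2-nitrobenzenesulfonyl chloride (Et3N, CH2Cl2) to give N12-(2-nitrobenzenesulfonyl)-tri-Boc-spermine F1. Epoxide 3 is opened with vinylmagnesium bromide (CuI cat., THF, −30 °C) to give (S)-tridec-1-en-4-ol F2. A Fukuyama–Mitsunobu coupling of the two (PPh3, DIAD, toluene) inverts the carbinol carbon and should give the (R)-N-(tridec-1-en-4-yl)sulfonamide F3. Oxidative cleavage of the vinyl group (RuCl3 cat., NaIO4, MeCN/EtOAc/H2O) gives the (R)-3-(N-nosylamino)dodecanoic acid F4. Thiophenol and K2CO3 in DMF remove the sulfonyl group to give the (R)-3-(alkylamino)dodecanoic acid F5. Methanolic HCl at reflux followed by NaOMe esterifies the acid and strips the carbamates, which delivers 13.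

**Step 8 (macrolactamisation).**
- What may go wrong: oligomerisation, or acylation at an inner nitrogen (N9 or N14), may compete if the template fails to organise the chain.
- Fallback from 11 back to 14. It uses ring strain and a transamidation relay (zip reaction) in place of ester activation. TFA in CH2Cl2 removes the three Boc groups. On liberation of the free base 12 (aq NaOH, then MeOH, 40 °C), N9 attacks the strained lactam through a six-membered tetrahedral intermediate. This gives the eight-membered lactam (R)-1-{4-[(3-aminopropyl)amino]butyl}-4-nonyl-1,5-diazocan-2-one F6. Potassium 3-aminopropylamide in 1,3-diaminopropane (rt) then moves the acyl group to N14 through a seven-membered intermediate. This gives the thirteen-membered lactam (R)-1-(3-aminopropyl)-4-nonyl-1,5,9-triazacyclotridecan-2-one F7. The acyl group moves on to N1, where deprotonation of the only secondary amide holds the equilibrium, and an aqueous quench gives 14.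

**Step 5 (aziridine closure).**
- What may go wrong: the hydrazide may capture the activated alcohol, the reaction may stall at a cyclic P–N–O adduct, or the aziridine may open under acid while phosphorus residues are removed. Such residues would also poison step 6.
- Fallback from 2 and 7 back to 9. The amine meets a preformed bis-electrophile, so no N/O differentiation and no phosphorus reagent are needed. Resolution of 2 with the enantiomeric catalyst (R,R)-(salen)Co(OAc) and H2O (0.45 equiv) gives (S)-undecane-1,2-diol F8. SOCl2 (Et3N, CH2Cl2, 0 °C) gives (4S)-4-nonyl-1,3,2-dioxathiolane 2-oxide F9. RuCl3 (cat.) with NaIO4 oxidises this to (S)-4-nonyl-1,3,2-dioxathiolane 2,2-dioxide F10. Amine 7 opens the cyclic sulfate at the CH2 carbon (THF, rt → 50 °C) to give the zwitterionic (S)-β-amino hydrogen sulfate F11. Warm aqueous NaOH with toluene then closes the ring in a Wenker-type displacement of sulfate, with inversion at the secondary carbon, which gives 9.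

Further compounds
F1 | step 6 | N12-(2-nitrobenzenesulfonyl)-N1,N4,N9-tri-Boc-spermine | O=S(=O)(NCCCN(C(=O)OC(C)(C)C)CCCCN(C(=O)OC(C)(C)C)CCCNC(=O)OC(C)(C)C)c1ccccc1[N+](=O)[O-]
F2 | step 6 | (S)-tridec-1-en-4-ol | CCCCCCCCC[C@H](O)CC=C
F3 | step 6 | (R)-N-(tridec-1-en-4-yl)-N-(tri-Boc-spermine chain)-2-nitrobenzenesulfonamide | CCCCCCCCC[C@@H](N(CCCN(C(=O)OC(C)(C)C)CCCCN(C(=O)OC(C)(C)C)CCCNC(=O)OC(C)(C)C)S(=O)(=O)c1ccccc1[N+](=O)[O-])CC=C
F4 | step 6 | (R)-3-[N-(2-nitrobenzenesulfonyl)-N-(tri-Boc-spermine chain)amino]dodecanoic acid | CCCCCCCCC[C@@H](N(CCCN(C(=O)OC(C)(C)C)CCCCN(C(=O)OC(C)(C)C)CCCNC(=O)OC(C)(C)C)S(=O)(=O)c1ccccc1[N+](=O)[O-])CC(=O)O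
F5 | step 6 | (R)-3-[(tri-Boc-spermine chain)amino]dodecanoic acid | CCCCCCCCC[C@@H](NCCCN(C(=O)OC(C)(C)C)CCCCN(C(=O)OC(C)(C)C)CCCNC(=O)OC(C)(C)C)CC(=O)O
F6 | step 8 | (R)-1-{4-[(3-aminopropyl)amino]butyl}-4-nonyl-1,5-diazocan-2-one | CCCCCCCCC[C@@H]1CC(=O)N(CCCCNCCCN)CCCN1
F7 | step 8 | (R)-1-(3-aminopropyl)-4-nonyl-1,5,9-triazacyclotridecan-2-one | CCCCCCCCC[C@@H]1CC(=O)N(CCCN)CCCCNCCCN1
F8 | step 5 | (S)-undecane-1,2-diol | CCCCCCCCC[C@H](O)CO
F9 | step 5 | (4S)-4-nonyl-1,3,2-dioxathiolane 2-oxide (both sulfur epimers) | CCCCCCCCC[C@H]1COS(=O)O1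
F10 | step 5 | (S)-4-nonyl-1,3,2-dioxathiolane 2,2-dioxide | CCCCCCCCC[C@H]1COS(=O)(=O)O1
F11 | step 5 | (S)-1-[(tri-Boc-spermine chain)amino]undecan-2-yl hydrogen sulfate | CCCCCCCCC[C@H](OS(=O)(=O)O)CNCCCN(C(=O)OC(C)(C)C)CCCCN(C(=O)OC(C)(C)C)CCCNC(=O)OC(C)(C)C
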